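Slowness in a flask with equal charges grows with dilution: for a single step of rate constant k, the reciprocal of the fraction left climbs linearly in time, and that fraction stands at half after the reciprocal of k[substrate] at the start.

| flask | substrate | partner | temperature | remark | time |
|---|---|---|---|---|---|
| green | 0.066 M | 1 equiv | 5 °C | run made earlier |  |
| red | 0.19 M | 1 equiv | 16 °C | run made earlier |  |
| north | 0.050 M | 1.00 equiv |  | at 20 °C until 10 min, from then on at 0 °C | 20 min |
| south | 0.15 M | 1.00 equiv |  | at 20 °C throughout | 20 min |

| run | time / min | target / % |
|---|---|---|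
| green | 5.00 | 15.0 |
| green | 10.0 | 25.2 |
| green | 15.0 | 27.6 |
| green | 20.0 | 34.0 |
| red | 0.833 | 17.8 |
| red | 2.00 | 31.1 |
| red | 4.00 | 41.0 |
| red | 10.0 | 48.4 |

(scatter of a reading: 1 percentage point)

- which one finishes higher in amount of target, in percent of the substrate charged ("neither" within 2 percentage points) (north / south / neither)
- amount of target at the end, in percent of the substrate charged, north
- amount of target at the end, in percent of the substrate charged, south

The readings show target, so what is not yet target serves as the fraction left. The first red reading then gives k = 1.37 M⁻¹ min⁻¹, and the first green reading 0.535 M⁻¹ min⁻¹. Together they give 57.1 kJ mol⁻¹, so k is 1.89 M⁻¹ min⁻¹ at 20 °C and 0.340 M⁻¹ min⁻¹ at 0 °C.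

So the half-time by charge, the second-order half-life, is 10.6 min for warm north but 3.52 min for south. Counted in these half-times, north ends at 1.12, close to the red reading at 4.00 min (1.04), so this reckoning expects about 41.0% there. South ends at 5.68, past the last red reading (2.60), so this reckoning expects 48.4% or a little above, and south ahead.

The forecast, against these figures, gives 39.5% for north and 53% for south, with south ahead, and holds that “Any partner decay would hurt the dilute north flask more”.

The flasks give 32.5% in north and 41.8% in south, so south finishes higher, and north stands below its reckoned figure, as does south.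

    substrate + partner ⇌ target (K = 51.0 M⁻¹, k = 2.10 M⁻¹ min⁻¹, Ea = 57.0 kJ mol⁻¹, ΔH = −36.0 kJ mol⁻¹)
    substrate + partner ⇌ isomer of the product (K = 42.0 M⁻¹, k = 0.750 M⁻¹ min⁻¹, Ea = 42.0 kJ mol⁻¹, ΔH = −90.0 kJ mol⁻¹)
    partner → decomposed reagent (k = 0.0560 min⁻¹, Ea = 95.0 kJ mol⁻¹)
    partner → decomposition product (k = 7.00 × 10⁻⁵ min⁻¹, Ea = 114 kJ mol⁻¹)
    (constants at 20 °C)

At 20 °C the path from partner to decomposed reagent has by itself a half-life of 12.4 min, which warm north's 10.6 min nearly matches, while south's 3.52 min is shorter. A neighbour of south at 0.26 M, with a half-time of 2.04 min, ends at 46.8% of target, and one at 0.060 M, with 8.82 min, ends at 32.0%.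

The readings were generated by integration for substances that don't exist; noise was put on by code.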